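**Retrosynthetic overview**

1. Target 38 ⇐ removal of two MOM and three TIPS groups ⇐ chalcone 35 ⇐ lithiation of ring A (the C–H between OMe and OMOM) of alcohol 30, addition to enal 32, oxidation.
2. 30 ⇐ C3 ketone 29 ⇐ Meinwald hydride shift of 3,4-epoxide 28 ⇐ dihydropyran 27, whose C6 arylethyl chain comes from the C6 carboxyl of acid 18 (reduction, Wittig with 24, diimide).
3. Key disconnection: the C5–C6 bond of ring C (the tetrahydropyran), together with the 2,6-trans relation across O1 between ring D at C2 and the C6 substituent, maps onto the cis-5-aryl-6-(1-arylvinyl)-1,4-dioxan-2-one 15 by an Ireland–Claisen rearrangement.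
4. 15 ⇐ anti alcohol 14 ⇐ chelate-controlled reduction of enone 13 ⇐ Weinreb amide 5 (from (S)-4-hydroxymandelic acid 1 and diazoacetate 4) + ring A vinylstannane 9 (from acetophenone 6).
5. Ring order: rings A, B, D and E are bought as arenes; the dioxanone is closed in step 9 and exchanged for ring C in step 10; no other ring is formed.

Key step: step 10

Assumption: ring C is numbered O1, C2 (ring D), C3 (OH), C4 (ring A), C5, C6 (chain to ring E), ring B is the aryl of the enone, and the L-fructose-derived enantiomer of the Shi ketone is taken as accessible from L-sorbose.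

Remark: a chelate-controlled vinyl-metal addition to the corresponding α-alkoxy aldehyde would give the syn alcohol and hence the trans-dioxanone, so the anti alcohol is made by chelate-controlled reduction of the enone instead.

**Route**

Step 1
Reactants: 1 (S)-4-hydroxymandelic acid
Product: 2 (2S)-2-hydroxy-2-(4-hydroxyphenyl)-N-methoxy-N-methylacetamide
Conditions: MeNHOMe·HCl, EDC·HCl, HOBt, N-methylmorpholine, DMF, 0 °C → rt
Reagents that add atoms: N,O-dimethylhydroxylamine hydrochloride, CNOC.Cl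
Why: Carbodiimide/HOBt amide coupling (Weinreb amide formation) in which the amine outcompetes the secondary hydroxyl and the phenol for the active ester and the stereocentre is not touched.

Step 2
Reactants: 2 (2S)-2-hydroxy-2-(4-hydroxyphenyl)-N-methoxy-N-methylacetamide
Product: 3 (2S)-2-hydroxy-N-methoxy-N-methyl-2-[4-(triisopropylsilyloxy)phenyl]acetamide
Conditions: TIPSCl, imidazole, DMF, 0 °C → rt
Reagents that add atoms: triisopropylsilyl chloride, CC(C)[Si](Cl)(C(C)C)C(C)C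
Why: Silyl ether formation that should be selective for the phenol, because the bulky silyl chloride reacts only slowly with the hindered, electron-poor secondary hydroxyl.

Step 3
Reactants: 3 (2S)-2-hydroxy-N-methoxy-N-methyl-2-[4-(triisopropylsilyloxy)phenyl]acetamide; 4 tert-butyl diazoacetate
Product: 5 tert-butyl 2-{(1S)-2-[methoxy(methyl)amino]-2-oxo-1-[4-(triisopropylsilyloxy)phenyl]ethoxy}acetate
Conditions: Rh2(OAc)4 (1 mol %), CH2Cl2, rt, slow addition of 4
Reagents that add atoms: none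
Why: Rhodium-carbenoid O–H insertion builds the glycolate ether under neutral conditions, so the benzylic α-stereocentre cannot racemise as it might in a base-mediated Williamson alkylation.

Step 4
Reactants: 6 2',6'-dihydroxy-4'-methoxyacetophenone
Product: 7 1-[4-methoxy-2,6-bis(methoxymethoxy)phenyl]ethanone
Conditions: NaH, MOMCl, DMF, 0 °C → rt
Reagents that add atoms: chloromethyl methyl ether, COCCl
Why: O-alkylation of both phenoxides (MOM protection), with sodium hydride used because it breaks the hydrogen bonds to the carbonyl that slow amine-base protocols.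

Step 5
Reactants: 7 1-[4-methoxy-2,6-bis(methoxymethoxy)phenyl]ethanone
Product: 8 1-[4-methoxy-2,6-bis(methoxymethoxy)phenyl]ethenyl trifluoromethanesulfonate
Conditions: KN(SiMe3)2, THF, −78 °C; PhNTf2, −78 → 0 °C
Reagents that add atoms: N-phenylbis(trifluoromethanesulfonimide), O=S(=O)(N(c1ccccc1)S(=O)(=O)C(F)(F)F)C(F)(F)F
Why: Enol triflate formation by O-sulfonylation of the potassium enolate of the methyl ketone, which has only one enolisable position.

Step 6
Reactants: 8 1-[4-methoxy-2,6-bis(methoxymethoxy)phenyl]ethenyl trifluoromethanesulfonate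
Product: 9 trimethyl{1-[4-methoxy-2,6-bis(methoxymethoxy)phenyl]ethenyl}stannane
Conditions: Me3SnSnMe3, Pd(PPh3)4 (5 mol %), LiCl, THF, 65 °C
Reagents that add atoms: hexamethylditin, C[Sn](C)(C)[Sn](C)(C)C
Why: Palladium-catalysed stannylation of an enol triflate with a distannane (Stille-type coupling), with LiCl assisting the transmetalation.

Step 7
Reactants: 9 trimethyl{1-[4-methoxy-2,6-bis(methoxymethoxy)phenyl]ethenyl}stannane; 5 tert-butyl 2-{(1S)-2-[methoxy(methyl)amino]-2-oxo-1-[4-(triisopropylsilyloxy)phenyl]ethoxy}acetate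
Product: 13 tert-butyl 2-{[(1S)-3-[4-methoxy-2,6-bis(methoxymethoxy)phenyl]-2-oxo-1-[4-(triisopropylsilyloxy)phenyl]but-3-en-1-yl]oxy}acetate, via vinyllithium 10 (not isolated), via vinylmagnesium bromide 11 (not isolated), via magnesium hemiaminal 12 (not isolated)
Conditions: MeLi, THF, −78 °C; MgBr2·OEt2; then 5, −78 → −10 °C; poured into cold aq. citric acid
Reagents that add atoms: none
Why: Tin–lithium exchange, transmetalation to magnesium and Weinreb ketone synthesis, in which the chelated hemiaminal 12 stops at the ketone stage and shields the α-aryl-α-alkoxy stereocentre until the cold acidic quench, while the tert-butyl ester should be inert to the hindered vinylmagnesium reagent at low temperature.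

Step 8
Reactants: 13 tert-butyl 2-{[(1S)-3-[4-methoxy-2,6-bis(methoxymethoxy)phenyl]-2-oxo-1-[4-(triisopropylsilyloxy)phenyl]but-3-en-1-yl]oxy}acetate
Product: 14 tert-butyl 2-{[(1S,2R)-2-hydroxy-3-[4-methoxy-2,6-bis(methoxymethoxy)phenyl]-1-[4-(triisopropylsilyloxy)phenyl]but-3-en-1-yl]oxy}acetate
Conditions: Zn(BH4)2, Et2O, −30 °C
Reagents that add atoms: none
Why: Cram-chelate-controlled 1,2-reduction in which zinc bridges the ketone and α-ether oxygens and hydride enters the five-membered chelate on the face away from ring D, setting the (2R) carbinol anti to the ether oxygen.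

Step 9
Reactants: 14 tert-butyl 2-{[(1S,2R)-2-hydroxy-3-[4-methoxy-2,6-bis(methoxymethoxy)phenyl]-1-[4-(triisopropylsilyloxy)phenyl]but-3-en-1-yl]oxy}acetate
Product: 15 (5S,6R)-6-{1-[4-methoxy-2,6-bis(methoxymethoxy)phenyl]ethenyl}-5-[4-(triisopropylsilyloxy)phenyl]-1,4-dioxan-2-one (5,6-cis)
Conditions: KOC(CH3)3 (0.2 equiv), THF (0.02 M), 0 °C → rt
Reagents that add atoms: none
Why: Alkoxide-catalysed intramolecular transesterification (6-exo-trig lactonisation) releases tert-butanol without the acid that would endanger the MOM ethers and the electron-rich arylvinyl group, and the anti alcohol necessarily gives the 5,6-cis ring.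

Step 10
Reactants: 15 (5S,6R)-6-{1-[4-methoxy-2,6-bis(methoxymethoxy)phenyl]ethenyl}-5-[4-(triisopropylsilyloxy)phenyl]-1,4-dioxan-2-one
Product: 18 (2R,6R)-4-[4-methoxy-2,6-bis(methoxymethoxy)phenyl]-6-[4-(triisopropylsilyloxy)phenyl]-3,6-dihydro-2H-pyran-2-carboxylic acid (2,6-trans), via silyl ketene acetal 16 (not isolated), via trimethylsilyl ester 17 (not isolated)
Conditions: Me3SiCl/Et3N, LiN(SiMe3)2, THF, −78 °C → rt; PhMe, 80 °C; then H2O/THF, pH 5 buffer
Reagents that add atoms: none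
Why: LiN(SiMe3)2 removes a C3 proton of the dioxanone (the only acidic C–H) and Me3SiCl, present from the start, traps the enolate as the endocyclic silyl ketene acetal 16, which can reach the vinyl terminus only through a boat, bicyclo[2.2.2]octane-like [3,3] transition state. The closest known reaction is the Ireland–Claisen rearrangement of 6-alkenyl-1,4-dioxan-2-ones to 3,6-dihydro-2H-pyran-2-carboxylic acids, applied here to a 1-arylvinyl member of that class. Ring C closes by suprafacial C–C bond formation between the enolate carbon (future C6) and the vinyl CH2 (future C5) while the lactone C–O bond at the allylic carbon breaks, so the six-membered dioxanone is exchanged for the six-membered dihydropyran with the alkene at C3=C4. The new stereocentre (C6 of ring C) is controlled by the vinyl-bearing stereocentre of the dioxanone: the bond can form only on the ring face that carries the vinyl group, and because ring D is cis to that group the carboxyl ends up trans to ring D across O1. The step needs complete chirality transfer with no chair pathway; the ring tether excludes the chair, and ring A sits on the central allyl carbon, pointing away from the bicyclic array.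

Step 11
Reactants: 18 (2R,6R)-4-[4-methoxy-2,6-bis(methoxymethoxy)phenyl]-6-[4-(triisopropylsilyloxy)phenyl]-3,6-dihydro-2H-pyran-2-carboxylic acid
Product: 19 {(2R,6R)-4-[4-methoxy-2,6-bis(methoxymethoxy)phenyl]-6-[4-(triisopropylsilyloxy)phenyl]-3,6-dihydro-2H-pyran-2-yl}methanol
Conditions: LiAlH4, THF, 0 °C → rt; aq. NaOH work-up
Reagents that add atoms: none
Why: Hydride reduction of the carboxylic acid through its lithium carboxylate, which cannot epimerise at C6, while the alkene and the MOM and aryl TIPS ethers are inert.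

Step 12
Reactants: 19 {(2R,6R)-4-[4-methoxy-2,6-bis(methoxymethoxy)phenyl]-6-[4-(triisopropylsilyloxy)phenyl]-3,6-dihydro-2H-pyran-2-yl}methanol
Product: 20 (2R,6R)-4-[4-methoxy-2,6-bis(methoxymethoxy)phenyl]-6-[4-(triisopropylsilyloxy)phenyl]-3,6-dihydro-2H-pyran-2-carbaldehyde
Conditions: Dess–Martin periodinane, NaHCO3, CH2Cl2, 0 °C → rt
Reagents that add atoms: none
Why: Dess–Martin oxidation under bicarbonate buffering should give the α-alkoxy aldehyde without epimerising C6 or ionising the allylic benzylic C2–O1 bond.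

Step 13
Reactants: 21 4-hydroxybenzaldehyde
Product: 22 4-(triisopropylsilyloxy)benzaldehyde
Conditions: TIPSCl, imidazole, DMF, rt
Reagents that add atoms: triisopropylsilyl chloride, CC(C)[Si](Cl)(C(C)C)C(C)C
Why: Standard silyl ether formation on a phenol.

Step 14
Reactants: 22 4-(triisopropylsilyloxy)benzaldehyde
Product: 23 [4-(triisopropylsilyloxy)phenyl]methanol
Conditions: NaBH4, MeOH, 0 °C
Reagents that add atoms: none
Why: Borohydride reduction of an aldehyde, which leaves the aryl silyl ether intact at low temperature.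

Step 15
Reactants: 23 [4-(triisopropylsilyloxy)phenyl]methanol
Product: 24 triphenyl[4-(triisopropylsilyloxy)benzyl]phosphonium bromide
Conditions: PPh3·HBr, MeCN, 60 °C
Reagents that add atoms: triphenylphosphine hydrobromide, [Br-].c1ccc(cc1)[PH+](c1ccccc1)c1ccccc1
Why: Phosphonium salt formation directly from an electron-rich benzylic alcohol, by acid-promoted ionisation and capture by triphenylphosphine.

Step 16
Reactants: 24 triphenyl[4-(triisopropylsilyloxy)benzyl]phosphonium bromide; 20 (2R,6R)-4-[4-methoxy-2,6-bis(methoxymethoxy)phenyl]-6-[4-(triisopropylsilyloxy)phenyl]-3,6-dihydro-2H-pyran-2-carbaldehyde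
Product: 26 (2R,6R)-4-[4-methoxy-2,6-bis(methoxymethoxy)phenyl]-2-[4-(triisopropylsilyloxy)phenyl]-6-{2-[4-(triisopropylsilyloxy)phenyl]ethenyl}-5,6-dihydro-2H-pyran (E/Z mixture), via phosphonium ylide 25 (not isolated)
Conditions: NaN(SiMe3)2, THF, −78 → 0 °C; then 20, −78 °C → rt
Reagents that add atoms: none
Why: Wittig olefination with a semi-stabilised benzylic ylide, where the alkene geometry is irrelevant because the double bond is reduced next and addition at low temperature without excess base should keep C6 intact.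

Step 17
Reactants: 26 (2R,6R)-4-[4-methoxy-2,6-bis(methoxymethoxy)phenyl]-2-[4-(triisopropylsilyloxy)phenyl]-6-{2-[4-(triisopropylsilyloxy)phenyl]ethenyl}-5,6-dihydro-2H-pyran
Product: 27 (2R,6S)-4-[4-methoxy-2,6-bis(methoxymethoxy)phenyl]-2-[4-(triisopropylsilyloxy)phenyl]-6-{2-[4-(triisopropylsilyloxy)phenyl]ethyl}-5,6-dihydro-2H-pyran
Conditions: 2-nitrobenzenesulfonylhydrazide, Et3N, CH2Cl2, rt
Reagents that add atoms: none
Why: Diimide reduction is selective for the 1,2-disubstituted alkene over the hindered trisubstituted ring alkene and, unlike catalytic hydrogenation, leaves the benzylic C–O bonds alone.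

Step 18
Reactants: 27 (2R,6S)-4-[4-methoxy-2,6-bis(methoxymethoxy)phenyl]-2-[4-(triisopropylsilyloxy)phenyl]-6-{2-[4-(triisopropylsilyloxy)phenyl]ethyl}-5,6-dihydro-2H-pyran
Product: 28 (1S,2S,4S,6S)-6-[4-methoxy-2,6-bis(methoxymethoxy)phenyl]-2-[4-(triisopropylsilyloxy)phenyl]-4-{2-[4-(triisopropylsilyloxy)phenyl]ethyl}-3,7-dioxabicyclo[4.1.0]heptane (3,4-epoxide of ring C with the oxirane oxygen on the face opposite ring D)
Conditions: L-fructose-derived Shi ketone (0.3 equiv), KHSO5 (Oxone), K2CO3, Bu4NHSO4, MeCN/CH2(OMe)2–aq. Na2B4O7 buffer (pH 10.5), 0 °C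
Reagents that add atoms: potassium peroxymonosulfate (Oxone, KHSO5), OOS(=O)(=O)[O-].[K+]
Why: Shi asymmetric epoxidation, in which this ketone enantiomer delivers oxygen to the face of a 1-arylcyclohexene-type alkene that leads to the (S,S) oxide; in 27 that is the face anti to ring D, which is also the sterically preferred one, and the basic buffer preserves the acid-labile epoxide.

Step 19
Reactants: 28 3,4-epoxide of ring C (oxirane oxygen anti to ring D)
Product: 29 (2S,4S,6S)-4-[4-methoxy-2,6-bis(methoxymethoxy)phenyl]-2-[4-(triisopropylsilyloxy)phenyl]-6-{2-[4-(triisopropylsilyloxy)phenyl]ethyl}oxan-3-one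
Conditions: InCl3 (10 mol %), THF, 0 °C → rt
Reagents that add atoms: none
Why: Meinwald rearrangement, in which the Lewis acid opens the benzylic C4–O bond to a cation stabilised by ring A and the C3 hydrogen, lying on the face opposite the former oxirane oxygen, shifts suprafacially to C4, giving the C3 ketone with C4–H cis to ring D (ring A trans to ring D and cis to the C6 chain).

Step 20
Reactants: 29 (2S,4S,6S)-4-[4-methoxy-2,6-bis(methoxymethoxy)phenyl]-2-[4-(triisopropylsilyloxy)phenyl]-6-{2-[4-(triisopropylsilyloxy)phenyl]ethyl}oxan-3-one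
Product: 30 (2S,3S,4S,6S)-4-[4-methoxy-2,6-bis(methoxymethoxy)phenyl]-2-[4-(triisopropylsilyloxy)phenyl]-6-{2-[4-(triisopropylsilyloxy)phenyl]ethyl}oxan-3-ol
Conditions: NaBH4, MeOH/THF, −40 °C
Reagents that add atoms: none
Why: Borohydride reduction of the chair with ring A and the C6 chain equatorial and ring D axial, where hydride attacks C3 axially on the face opposite the axial ring D to give the equatorial (3S) alcohol cis to ring D and trans to ring A, the low temperature suppressing enolisation towards C2 or C4.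

Step 21
Reactants: 22 4-(triisopropylsilyloxy)benzaldehyde; 31 (triphenylphosphoranylidene)acetaldehyde
Product: 32 (2E)-3-[4-(triisopropylsilyloxy)phenyl]prop-2-enal
Conditions: PhMe, 80 °C
Reagents that add atoms: none
Why: Wittig reaction with a stabilised formylmethylene ylide, which gives the (E)-enal.

Step 22
Reactants: 30 (2S,3S,4S,6S)-4-[4-methoxy-2,6-bis(methoxymethoxy)phenyl]-2-[4-(triisopropylsilyloxy)phenyl]-6-{2-[4-(triisopropylsilyloxy)phenyl]ethyl}oxan-3-ol; 32 (2E)-3-[4-(triisopropylsilyloxy)phenyl]prop-2-enal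
Product: 34 (2E)-1-{3-[(2S,3S,4S,6S)-3-hydroxy-2-[4-(triisopropylsilyloxy)phenyl]-6-{2-[4-(triisopropylsilyloxy)phenyl]ethyl}oxan-4-yl]-6-methoxy-2,4-bis(methoxymethoxy)phenyl}-3-[4-(triisopropylsilyloxy)phenyl]prop-2-en-1-ol (both carbinol epimers), via dilithio species 33 (not isolated)
Conditions: n-BuLi (2.3 equiv), TMEDA, THF, −78 → −20 °C; then 32, −78 °C; aq. NH4Cl
Reagents that add atoms: none
Why: Directed ortho-metalation, in which, after O-lithiation of the C3 hydroxyl, the only ring C–H flanked by two directing groups (OMe and OMOM on ring A) is lithiated and adds 1,2 to the enal, the new carbinol centre being destroyed in the next step.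

Step 23
Reactants: 34 ring A allylic benzylic alcohol (both carbinol epimers)
Product: 35 (2E)-1-{3-[(2S,3S,4S,6S)-3-hydroxy-2-[4-(triisopropylsilyloxy)phenyl]-6-{2-[4-(triisopropylsilyloxy)phenyl]ethyl}oxan-4-yl]-6-methoxy-2,4-bis(methoxymethoxy)phenyl}-3-[4-(triisopropylsilyloxy)phenyl]prop-2-en-1-one
Conditions: MnO2, CH2Cl2, rt
Reagents that add atoms: none
Why: MnO2 oxidises only the doubly activated (benzylic and allylic) alcohol and should leave the unactivated C3 secondary alcohol untouched.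

Step 24
Reactants: 35 protected chalcone (two MOM and three TIPS ethers)
Product: 37 (2E)-1-{2,4-dihydroxy-3-[(2S,3S,4S,6S)-3-hydroxy-2-[4-(triisopropylsilyloxy)phenyl]-6-{2-[4-(triisopropylsilyloxy)phenyl]ethyl}oxan-4-yl]-6-methoxyphenyl}-3-[4-(triisopropylsilyloxy)phenyl]prop-2-en-1-one, via tris(trimethylsilyl) ether 36 (not isolated)
Conditions: Me3SiOTf, 2,2′-bipyridyl, CH2Cl2, 0 °C → rt; then H2O
Reagents that add atoms: none
Why: Silyl-triflate/bipyridyl cleavage of aryl MOM ethers followed by hydrolysis of the resulting trimethylsilyl ethers, chosen because it avoids the Brønsted acid that could ionise the benzylic C2–O1 bond and epimerise C2.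

Step 25
Reactants: 37 tris(triisopropylsilyl) ether of the target
Product: 38 (2E)-1-{2,4-dihydroxy-3-[(2S,3S,4S,6S)-3-hydroxy-2-(4-hydroxyphenyl)-6-[2-(4-hydroxyphenyl)ethyl]oxan-4-yl]-6-methoxyphenyl}-3-(4-hydroxyphenyl)prop-2-en-1-one (target)
Conditions: Bu4NF, AcOH, THF, 0 °C → rt
Reagents that add atoms: none
Why: Fluoride-mediated desilylation of the three aryl silyl ethers, buffered with acetic acid so that the 2′-hydroxychalcone should not cyclise and C2 should not epimerise.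

**Compound list**

1 | (S)-4-hydroxymandelic acid | O[C@H](C(=O)O)c1ccc(O)cc1 | starting material
2 | (2S)-2-hydroxy-2-(4-hydroxyphenyl)-N-methoxy-N-methylacetamide | CON(C)C(=O)[C@@H](O)c1ccc(O)cc1 | intermediate
3 | (2S)-2-hydroxy-N-methoxy-N-methyl-2-[4-(triisopropylsilyloxy)phenyl]acetamide | CON(C)C(=O)[C@@H](O)c1ccc(O[Si](C(C)C)(C(C)C)C(C)C)cc1 | intermediate
4 | tert-butyl diazoacetate | CC(C)(C)OC(=O)C=[N+]=[N-] | starting material
5 | tert-butyl 2-{(1S)-2-[methoxy(methyl)amino]-2-oxo-1-[4-(triisopropylsilyloxy)phenyl]ethoxy}acetate | CON(C)C(=O)[C@@H](OCC(=O)OC(C)(C)C)c1ccc(O[Si](C(C)C)(C(C)C)C(C)C)cc1 | intermediate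
6 | 2',6'-dihydroxy-4'-methoxyacetophenone | CC(=O)c1c(O)cc(OC)cc1O | starting material
7 | 1-[4-methoxy-2,6-bis(methoxymethoxy)phenyl]ethanone | CC(=O)c1c(OCOC)cc(OC)cc1OCOC | intermediate
8 | 1-[4-methoxy-2,6-bis(methoxymethoxy)phenyl]ethenyl trifluoromethanesulfonate | C=C(OS(=O)(=O)C(F)(F)F)c1c(OCOC)cc(OC)cc1OCOC | intermediate
9 | trimethyl{1-[4-methoxy-2,6-bis(methoxymethoxy)phenyl]ethenyl}stannane | C=C([Sn](C)(C)C)c1c(OCOC)cc(OC)cc1OCOC | intermediate
10 | {1-[4-methoxy-2,6-bis(methoxymethoxy)phenyl]ethenyl}lithium (not isolated) | [Li]C(=C)c1c(OCOC)cc(OC)cc1OCOC | intermediate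
11 | {1-[4-methoxy-2,6-bis(methoxymethoxy)phenyl]ethenyl}magnesium bromide (not isolated) | Br[Mg]C(=C)c1c(OCOC)cc(OC)cc1OCOC | intermediate
12 | bromomagnesium N-methoxy-N-methyl hemiaminal from 11 and 5 (tetrahedral adduct, hemiaminal carbon undefined; not isolated) | CON(C)C(O[Mg]Br)(C(=C)c1c(OCOC)cc(OC)cc1OCOC)[C@@H](OCC(=O)OC(C)(C)C)c1ccc(O[Si](C(C)C)(C(C)C)C(C)C)cc1 | intermediate
13 | tert-butyl 2-{[(1S)-3-[4-methoxy-2,6-bis(methoxymethoxy)phenyl]-2-oxo-1-[4-(triisopropylsilyloxy)phenyl]but-3-en-1-yl]oxy}acetate | C=C(C(=O)[C@@H](OCC(=O)OC(C)(C)C)c1ccc(O[Si](C(C)C)(C(C)C)C(C)C)cc1)c1c(OCOC)cc(OC)cc1OCOC | intermediate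
14 | tert-butyl 2-{[(1S,2R)-2-hydroxy-3-[4-methoxy-2,6-bis(methoxymethoxy)phenyl]-1-[4-(triisopropylsilyloxy)phenyl]but-3-en-1-yl]oxy}acetate (anti) | CC(C)(C)OC(=O)CO[C@@H](c1ccc(O[Si](C(C)C)(C(C)C)C(C)C)cc1)[C@H](O)C(=C)c1c(OCOC)cc(OC)cc1OCOC | intermediate
15 | (5S,6R)-6-{1-[4-methoxy-2,6-bis(methoxymethoxy)phenyl]ethenyl}-5-[4-(triisopropylsilyloxy)phenyl]-1,4-dioxan-2-one (5,6-cis) | O=C1CO[C@@H](c2ccc(O[Si](C(C)C)(C(C)C)C(C)C)cc2)[C@@H](C(=C)c2c(OCOC)cc(OC)cc2OCOC)O1 | intermediate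
16 | trimethylsilyl ketene acetal of 15 (O-silyl enol ether of the lactone, stereocentres as in 15; not isolated) | C[Si](C)(C)OC1=CO[C@@H](c2ccc(O[Si](C(C)C)(C(C)C)C(C)C)cc2)[C@@H](C(=C)c2c(OCOC)cc(OC)cc2OCOC)O1 | intermediate
17 | trimethylsilyl ester of acid 18 (not isolated) | C[Si](C)(C)OC(=O)[C@H]1CC(c2c(OCOC)cc(OC)cc2OCOC)=C[C@H](c2ccc(O[Si](C(C)C)(C(C)C)C(C)C)cc2)O1 | intermediate
18 | (2R,6R)-4-[4-methoxy-2,6-bis(methoxymethoxy)phenyl]-6-[4-(triisopropylsilyloxy)phenyl]-3,6-dihydro-2H-pyran-2-carboxylic acid (2,6-trans; the carboxyl carbon is C6 of ring C) | OC(=O)[C@H]1CC(c2c(OCOC)cc(OC)cc2OCOC)=C[C@H](c2ccc(O[Si](C(C)C)(C(C)C)C(C)C)cc2)O1 | intermediate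
19 | {(2R,6R)-4-[4-methoxy-2,6-bis(methoxymethoxy)phenyl]-6-[4-(triisopropylsilyloxy)phenyl]-3,6-dihydro-2H-pyran-2-yl}methanol | OC[C@H]1CC(c2c(OCOC)cc(OC)cc2OCOC)=C[C@H](c2ccc(O[Si](C(C)C)(C(C)C)C(C)C)cc2)O1 | intermediate
20 | (2R,6R)-4-[4-methoxy-2,6-bis(methoxymethoxy)phenyl]-6-[4-(triisopropylsilyloxy)phenyl]-3,6-dihydro-2H-pyran-2-carbaldehyde | O=C[C@H]1CC(c2c(OCOC)cc(OC)cc2OCOC)=C[C@H](c2ccc(O[Si](C(C)C)(C(C)C)C(C)C)cc2)O1 | intermediate
21 | 4-hydroxybenzaldehyde | O=Cc1ccc(O)cc1 | starting material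
22 | 4-(triisopropylsilyloxy)benzaldehyde | O=Cc1ccc(O[Si](C(C)C)(C(C)C)C(C)C)cc1 | intermediate
23 | [4-(triisopropylsilyloxy)phenyl]methanol | OCc1ccc(O[Si](C(C)C)(C(C)C)C(C)C)cc1 | intermediate
24 | triphenyl[4-(triisopropylsilyloxy)benzyl]phosphonium bromide | [Br-].CC(C)[Si](C(C)C)(C(C)C)Oc1ccc(C[P+](c2ccccc2)(c2ccccc2)c2ccccc2)cc1 | intermediate
25 | triphenyl[4-(triisopropylsilyloxy)benzylidene]phosphorane (ylide, not isolated) | CC(C)[Si](C(C)C)(C(C)C)Oc1ccc(C=P(c2ccccc2)(c2ccccc2)c2ccccc2)cc1 | intermediate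
26 | (2R,6R)-4-[4-methoxy-2,6-bis(methoxymethoxy)phenyl]-2-[4-(triisopropylsilyloxy)phenyl]-6-{2-[4-(triisopropylsilyloxy)phenyl]ethenyl}-5,6-dihydro-2H-pyran (E/Z mixture) | CC(C)[Si](C(C)C)(C(C)C)Oc1ccc(C=C[C@H]2CC(c3c(OCOC)cc(OC)cc3OCOC)=C[C@H](c3ccc(O[Si](C(C)C)(C(C)C)C(C)C)cc3)O2)cc1 | intermediate
27 | (2R,6S)-4-[4-methoxy-2,6-bis(methoxymethoxy)phenyl]-2-[4-(triisopropylsilyloxy)phenyl]-6-{2-[4-(triisopropylsilyloxy)phenyl]ethyl}-5,6-dihydro-2H-pyran (2,6-trans) | CC(C)[Si](C(C)C)(C(C)C)Oc1ccc(CC[C@H]2CC(c3c(OCOC)cc(OC)cc3OCOC)=C[C@H](c3ccc(O[Si](C(C)C)(C(C)C)C(C)C)cc3)O2)cc1 | intermediate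
28 | (1S,2S,4S,6S)-6-[4-methoxy-2,6-bis(methoxymethoxy)phenyl]-2-[4-(triisopropylsilyloxy)phenyl]-4-{2-[4-(triisopropylsilyloxy)phenyl]ethyl}-3,7-dioxabicyclo[4.1.0]heptane (3,4-epoxide of ring C, oxygen anti to ring D) | COc1cc(OCOC)c([C@@]23C[C@H](CCc4ccc(O[Si](C(C)C)(C(C)C)C(C)C)cc4)O[C@@H](c4ccc(O[Si](C(C)C)(C(C)C)C(C)C)cc4)[C@@H]2O3)c(OCOC)c1 | intermediate
29 | (2S,4S,6S)-4-[4-methoxy-2,6-bis(methoxymethoxy)phenyl]-2-[4-(triisopropylsilyloxy)phenyl]-6-{2-[4-(triisopropylsilyloxy)phenyl]ethyl}oxan-3-one | COc1cc(OCOC)c([C@@H]2C[C@H](CCc3ccc(O[Si](C(C)C)(C(C)C)C(C)C)cc3)O[C@@H](c3ccc(O[Si](C(C)C)(C(C)C)C(C)C)cc3)C2=O)c(OCOC)c1 | intermediate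
30 | (2S,3S,4S,6S)-4-[4-methoxy-2,6-bis(methoxymethoxy)phenyl]-2-[4-(triisopropylsilyloxy)phenyl]-6-{2-[4-(triisopropylsilyloxy)phenyl]ethyl}oxan-3-ol | COc1cc(OCOC)c([C@@H]2C[C@H](CCc3ccc(O[Si](C(C)C)(C(C)C)C(C)C)cc3)O[C@@H](c3ccc(O[Si](C(C)C)(C(C)C)C(C)C)cc3)[C@H]2O)c(OCOC)c1 | intermediate
31 | (triphenylphosphoranylidene)acetaldehyde | O=CC=P(c1ccccc1)(c1ccccc1)c1ccccc1 | starting material
32 | (2E)-3-[4-(triisopropylsilyloxy)phenyl]prop-2-enal | O=C/C=C/c1ccc(O[Si](C(C)C)(C(C)C)C(C)C)cc1 | intermediate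
33 | dilithio species of 30 (C3 lithium alkoxide and ring A aryllithium between OMe and OMOM; not isolated) | COc1cc(OCOC)c([C@@H]2C[C@H](CCc3ccc(O[Si](C(C)C)(C(C)C)C(C)C)cc3)O[C@@H](c3ccc(O[Si](C(C)C)(C(C)C)C(C)C)cc3)[C@H]2O[Li])c(OCOC)c1[Li] | intermediate
34 | (2E)-1-{3-[(2S,3S,4S,6S)-3-hydroxy-2-[4-(triisopropylsilyloxy)phenyl]-6-{2-[4-(triisopropylsilyloxy)phenyl]ethyl}oxan-4-yl]-6-methoxy-2,4-bis(methoxymethoxy)phenyl}-3-[4-(triisopropylsilyloxy)phenyl]prop-2-en-1-ol (both carbinol epimers) | COc1cc(OCOC)c([C@@H]2C[C@H](CCc3ccc(O[Si](C(C)C)(C(C)C)C(C)C)cc3)O[C@@H](c3ccc(O[Si](C(C)C)(C(C)C)C(C)C)cc3)[C@H]2O)c(OCOC)c1C(O)/C=C/c1ccc(O[Si](C(C)C)(C(C)C)C(C)C)cc1 | intermediate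
35 | (2E)-1-{3-[(2S,3S,4S,6S)-3-hydroxy-2-[4-(triisopropylsilyloxy)phenyl]-6-{2-[4-(triisopropylsilyloxy)phenyl]ethyl}oxan-4-yl]-6-methoxy-2,4-bis(methoxymethoxy)phenyl}-3-[4-(triisopropylsilyloxy)phenyl]prop-2-en-1-one | COc1cc(OCOC)c([C@@H]2C[C@H](CCc3ccc(O[Si](C(C)C)(C(C)C)C(C)C)cc3)O[C@@H](c3ccc(O[Si](C(C)C)(C(C)C)C(C)C)cc3)[C@H]2O)c(OCOC)c1C(=O)/C=C/c1ccc(O[Si](C(C)C)(C(C)C)C(C)C)cc1 | intermediate
36 | tris(trimethylsilyl) ether of 37 (both ring A phenols and the C3 hydroxyl silylated; not isolated) | COc1cc(O[Si](C)(C)C)c([C@@H]2C[C@H](CCc3ccc(O[Si](C(C)C)(C(C)C)C(C)C)cc3)O[C@@H](c3ccc(O[Si](C(C)C)(C(C)C)C(C)C)cc3)[C@H]2O[Si](C)(C)C)c(O[Si](C)(C)C)c1C(=O)/C=C/c1ccc(O[Si](C(C)C)(C(C)C)C(C)C)cc1 | intermediate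
37 | (2E)-1-{2,4-dihydroxy-3-[(2S,3S,4S,6S)-3-hydroxy-2-[4-(triisopropylsilyloxy)phenyl]-6-{2-[4-(triisopropylsilyloxy)phenyl]ethyl}oxan-4-yl]-6-methoxyphenyl}-3-[4-(triisopropylsilyloxy)phenyl]prop-2-en-1-one | COc1cc(O)c([C@@H]2C[C@H](CCc3ccc(O[Si](C(C)C)(C(C)C)C(C)C)cc3)O[C@@H](c3ccc(O[Si](C(C)C)(C(C)C)C(C)C)cc3)[C@H]2O)c(O)c1C(=O)/C=C/c1ccc(O[Si](C(C)C)(C(C)C)C(C)C)cc1 | intermediate
38 | (2E)-1-{2,4-dihydroxy-3-[(2S,3S,4S,6S)-3-hydroxy-2-(4-hydroxyphenyl)-6-[2-(4-hydroxyphenyl)ethyl]oxan-4-yl]-6-methoxyphenyl}-3-(4-hydroxyphenyl)prop-2-en-1-one (CNP0310862.1) | COc1cc(O)c([C@@H]2C[C@H](CCc3ccc(O)cc3)O[C@@H](c3ccc(O)cc3)[C@H]2O)c(O)c1C(=O)/C=C/c1ccc(O)cc1 | target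

**Step count and risks**

Total step count: 25. Longest linear sequence: 18 steps (1 → 2 → 3 → 5 → 13 → 14 → 15 → 18 → 19 → 20 → 26 → 27 → 28 → 29 → 30 → 34 → 35 → 37 → 38; the branch from 6 is equally long).

Steps most likely to fail:

1. Step 10 (Ireland–Claisen rearrangement). The boat transition state drives ring D and the arylvinyl group towards an eclipsed arrangement, so the rearrangement may be slower than decomposition of the ketene acetal (C-silylation, fragmentation). Fallback, setting out from enal 32 and returning at 27, with ring C built by hetero-Diels–Alder reaction, conjugate addition and cross-coupling: hydrogenation of the C=C bond of 32 (H2, Pd/C, EtOAc) would give 3-[4-(triisopropylsilyloxy)phenyl]propanal F1. An enantioselective hetero-Diels–Alder reaction of F1 with trans-1-methoxy-3-(trimethylsilyloxy)buta-1,3-diene, catalysed by the enantiomer of a chiral [Cr(salen)Cl] complex that leads to the 2S product, would give the cycloadduct (2S)-6-methoxy-2-{2-[4-(triisopropylsilyloxy)phenyl]ethyl}-4-(trimethylsilyloxy)-3,6-dihydro-2H-pyran F2. CF3CO2H would convert it into (2S)-2-{2-[4-(triisopropylsilyloxy)phenyl]ethyl}-2,3-dihydro-4H-pyran-4-one F3. Copper-catalysed (CuBr·SMe2) axial 1,4-addition of [4-(triisopropylsilyloxy)phenyl]magnesium bromide F4 (from commercial (4-bromophenoxy)triisopropylsilane and Mg) should give the 2,6-trans bromomagnesium enolate F5. Trapping in the same flask with N-(5-chloropyridin-2-yl)bis(trifluoromethanesulfonimide) would give (2R,6S)-2-[4-(triisopropylsilyloxy)phenyl]-6-{2-[4-(triisopropylsilyloxy)phenyl]ethyl}-5,6-dihydro-2H-pyran-4-yl trifluoromethanesulfonate F6. In parallel, 5-methoxyresorcinol would be protected (MOMCl, iPr2NEt) as 1-methoxy-3,5-bis(methoxymethoxy)benzene F7, lithiated between the two MOM ethers (n-BuLi, THF, 0 °C) to [4-methoxy-2,6-bis(methoxymethoxy)phenyl]lithium F8 and transmetalated (ZnCl2) to [4-methoxy-2,6-bis(methoxymethoxy)phenyl]zinc chloride F9. Negishi coupling of F6 with F9 (Pd(PPh3)4, THF, 60 °C) would give 27.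

2. Step 19 (Meinwald rearrangement). The C2–C3 ring bond may migrate instead of the hydride (ring contraction to a tetrahydrofuran carbaldehyde), or the α-aryl ketone may epimerise on the Lewis acid. Fallback, setting out from epoxide 28 and returning at ketone 29, with the hydride delivered from outside: BH3·THF with catalytic BF3·OEt2 should open the benzylic C4–O bond with anti hydride delivery to give (2S,3R,4S,6S)-4-[4-methoxy-2,6-bis(methoxymethoxy)phenyl]-2-[4-(triisopropylsilyloxy)phenyl]-6-{2-[4-(triisopropylsilyloxy)phenyl]ethyl}oxan-3-ol F10, which has C4 as required and the C3 hydroxyl on the wrong face. Dess–Martin oxidation of F10 would give 29, which step 20 reduces from the correct face.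

3. Step 18 (epoxidation). Oxygen transfer may be unselective between the two alkene faces, either because the chiral dioxirane cannot fit the hindered alkene or because a conformer with the C6 chain axial shields the wanted face. Fallback, setting out from 27 and returning at ketone 29, with the C3 and C4 oxygens set by osmylation: OsO4 (cat.) with N-methylmorpholine N-oxide should add anti to ring D to give (2S,3S,4S,6S)-4-[4-methoxy-2,6-bis(methoxymethoxy)phenyl]-2-[4-(triisopropylsilyloxy)phenyl]-6-{2-[4-(triisopropylsilyloxy)phenyl]ethyl}oxane-3,4-diol F11. A pinacol rearrangement with 1,2-hydride shift (pyridinium p-toluenesulfonate, CH2Cl2), ionising the tertiary benzylic C4 hydroxyl, would give 29.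

**Further compounds**

F1 | step 10 | 3-[4-(triisopropylsilyloxy)phenyl]propanal | O=CCCc1ccc(O[Si](C(C)C)(C(C)C)C(C)C)cc1
F2 | step 10 | (2S)-6-methoxy-2-{2-[4-(triisopropylsilyloxy)phenyl]ethyl}-4-(trimethylsilyloxy)-3,6-dihydro-2H-pyran (C6 epimers) | COC1C=C(O[Si](C)(C)C)C[C@H](CCc2ccc(O[Si](C(C)C)(C(C)C)C(C)C)cc2)O1
F3 | step 10 | (2S)-2-{2-[4-(triisopropylsilyloxy)phenyl]ethyl}-2,3-dihydro-4H-pyran-4-one | O=C1C[C@H](CCc2ccc(O[Si](C(C)C)(C(C)C)C(C)C)cc2)OC=C1
F4 | step 10 | [4-(triisopropylsilyloxy)phenyl]magnesium bromide | Br[Mg]c1ccc(O[Si](C(C)C)(C(C)C)C(C)C)cc1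
F5 | step 10 | bromomagnesium enolate of (2R,6S)-2-[4-(triisopropylsilyloxy)phenyl]-6-{2-[4-(triisopropylsilyloxy)phenyl]ethyl}oxan-4-one | CC(C)[Si](C(C)C)(C(C)C)Oc1ccc(CC[C@H]2CC(O[Mg]Br)=C[C@H](c3ccc(O[Si](C(C)C)(C(C)C)C(C)C)cc3)O2)cc1
F6 | step 10 | (2R,6S)-2-[4-(triisopropylsilyloxy)phenyl]-6-{2-[4-(triisopropylsilyloxy)phenyl]ethyl}-5,6-dihydro-2H-pyran-4-yl trifluoromethanesulfonate | CC(C)[Si](C(C)C)(C(C)C)Oc1ccc(CC[C@H]2CC(OS(=O)(=O)C(F)(F)F)=C[C@H](c3ccc(O[Si](C(C)C)(C(C)C)C(C)C)cc3)O2)cc1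
F7 | step 10 | 1-methoxy-3,5-bis(methoxymethoxy)benzene | COCOc1cc(OC)cc(OCOC)c1
F8 | step 10 | [4-methoxy-2,6-bis(methoxymethoxy)phenyl]lithium | [Li]c1c(OCOC)cc(OC)cc1OCOC
F9 | step 10 | [4-methoxy-2,6-bis(methoxymethoxy)phenyl]zinc chloride | Cl[Zn]c1c(OCOC)cc(OC)cc1OCOC
F10 | step 19 | (2S,3R,4S,6S)-4-[4-methoxy-2,6-bis(methoxymethoxy)phenyl]-2-[4-(triisopropylsilyloxy)phenyl]-6-{2-[4-(triisopropylsilyloxy)phenyl]ethyl}oxan-3-ol | COc1cc(OCOC)c([C@@H]2C[C@H](CCc3ccc(O[Si](C(C)C)(C(C)C)C(C)C)cc3)O[C@@H](c3ccc(O[Si](C(C)C)(C(C)C)C(C)C)cc3)[C@@H]2O)c(OCOC)c1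
F11 | step 18 | (2S,3S,4S,6S)-4-[4-methoxy-2,6-bis(methoxymethoxy)phenyl]-2-[4-(triisopropylsilyloxy)phenyl]-6-{2-[4-(triisopropylsilyloxy)phenyl]ethyl}oxane-3,4-diol | COc1cc(OCOC)c([C@@]2(O)C[C@H](CCc3ccc(O[Si](C(C)C)(C(C)C)C(C)C)cc3)O[C@@H](c3ccc(O[Si](C(C)C)(C(C)C)C(C)C)cc3)[C@@H]2O)c(OCOC)c1
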